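**Assumptions:** The target has no stereocentre and no E/Z-stereogenic alkene, so there is no enantiomer to select. Every compound that contributes skeletal carbon is numbered as a starting material; methyl and MOM groups are protecting groups.

## Retrosynthetic overview

1. Last steps: MOM removal, preceded by an aromatic Claisen rearrangement of a 7-O-prenyl ether to set the C8 1,1-dimethylallyl group.
2. Key disconnection C2–C1′: photostimulated radical (SRN1-type) C-arylation of a 3-oxidochromone (C2–H) with the fully prenylated B-ring aryl bromide. The flavonol 3-OH emerges unprotected.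
3. AC fragment: resorcinol → 3,5-dimethoxyphenol (C–H borylation/oxidation) → acylation/C1 insertion closes the pyranone → demethylation → 7-O-prenylation.
4. B fragment: catechol → ortho-lithiation/allylation → iodination then bromination (para to outer, then inner OMOM) → cross-metathesis to prenyl → I/Mg exchange and prenylation.
5. Ring order: A ring bought (resorcinol), C ring fused onto A, B ring (catechol) attached last through the radical step.

## Route

**Step 1**
Reactants: 1 resorcinol
Product: 2 1,3-dimethoxybenzene
Conditions: MeI, K2CO3, acetone, reflux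
Reagents that add atoms: iodomethane, CI
Why: Williamson etherification; the methyl ethers carry the ring through borylation and acylation and are all removed together in step 4.

**Step 2**
Reactants: 2
Product: 3 3,5-dimethoxyphenol
Conditions: [Ir(OMe)(cod)]2 (1 mol%), dtbpy, B2pin2, THF, 80 °C; then Oxone, acetone/H2O, rt (one pot)
Reagents that add atoms: Oxone (KHSO5), OOS(=O)(=O)[O-].[K+] (B2pin2, CC1(C)OB(OC1(C)C)B1OC(C)(C)C(C)(C)O1, adds boron transiently)
Why: Sterically controlled Ir-catalysed C–H borylation reaches only C5 (meta to both OMe), and ipso-oxidation of the boronate gives the 1,3,5-trioxygenated ring.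

**Step 3**
Reactants: 3; 4 methoxyacetic acid
Product: 5 3,5,7-trimethoxy-4H-chromen-4-one
Conditions: BF3·OEt2, 85 °C; then DMF, MsCl, 70 °C; aq NaOAc (one pot, two stages)
Reagents that add atoms: N,N-dimethylformamide, CN(C)C=O (supplies C2)
Why: BF3-mediated Friedel–Crafts/Fries acylation ortho to the free OH gives the chelated 2-hydroxyaryl methoxymethyl ketone; Vilsmeier-type formylation of its α-CH2 and cyclisation then closes the 3-methoxychromone, as in the one-pot isoflavone protocol.

**Step 4**
Reactants: 5
Product: 6 3,5,7-trihydroxy-4H-chromen-4-one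
Conditions: BBr3 (6 equiv), CH2Cl2, −78 °C → rt; MeOH quench
Reagents that add atoms: none
Why: Lewis-acid ether cleavage of all three methyl ethers, done before any alkene is present.

**Step 5**
Reactants: 6; 7 prenyl bromide (1-bromo-3-methylbut-2-ene)
Product: 8 3,5-dihydroxy-7-[(3-methylbut-2-en-1-yl)oxy]-4H-chromen-4-one
Conditions: K2CO3 (1.1 equiv), 7 (1.05 equiv), acetone, rt
Reagents that add atoms: none
Why: Selective Williamson O-alkylation at the most acidic, non-chelated 7-OH; the prenyl ether also masks O7 during the radical step and is the Claisen precursor.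

**Step 6**
Reactants: 9 catechol
Product: 10 1,2-bis(methoxymethoxy)benzene
Conditions: MOMCl, i-Pr2NEt, CH2Cl2, 0 °C → rt
Reagents that add atoms: chloromethyl methyl ether, COCCl
Why: Acetal protection; OMOM is a strong ortho-metalation director and comes off under mild acid at the end.

**Step 7**
Reactants: 10; 11 allyl bromide
Product: 12 1-allyl-2,3-bis(methoxymethoxy)benzene
Conditions: n-BuLi, THF, 0 °C; then 11, −78 °C → rt
Reagents that add atoms: none
Why: Directed ortho-metalation beside OMOM, then allylation; allyl is used as a halogenation-tolerant prenyl precursor.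

**Step 8**
Reactants: 12
Product: 13 1-bromo-2-iodo-4,5-bis(methoxymethoxy)-3-(prop-2-en-1-yl)benzene
Conditions: NIS (1.05 equiv), TFA (10 mol%), MeCN, 0 °C; then NBS (1.05 equiv), 0 °C → rt, dark
Reagents that add atoms: N-iodosuccinimide, O=C1CCC(=O)N1I; N-bromosuccinimide, O=C1CCC(=O)N1Br
Why: Electrophilic aromatic substitution; the in-plane outer OMOM directs iodine para (next to the allyl group), then the twisted inner OMOM directs bromine para, as in the halogenation of 2,3-dimethoxytoluene.

**Step 9**
Reactants: 13; 14 2-methyl-2-butene
Product: 15 1-bromo-2-iodo-4,5-bis(methoxymethoxy)-3-(3-methylbut-2-en-1-yl)benzene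
Conditions: Grubbs II (3 mol%), 14/CH2Cl2 (1:1), 40 °C
Reagents that add atoms: none
Why: Olefin cross-metathesis converts allyl to prenyl; done while only one alkene is present, so no ring-closing metathesis can compete.

**Step 10**
Reactants: 15; 7 prenyl bromide
Product: 16 1-bromo-4,5-bis(methoxymethoxy)-2,3-bis(3-methylbut-2-en-1-yl)benzene
Conditions: i-PrMgCl·LiCl (1.05 equiv), THF, −40 °C; then Li2CuCl4 (5 mol%), 7, −40 → 0 °C
Reagents that add atoms: none
Why: I/Mg exchange is far faster than Br/Mg exchange, so only the iodide is metalated; Cu-catalysed SN2 coupling with prenyl bromide gives the linear prenyl group and leaves the C1′ bromide in place.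

**Step 11 (key step)**
Reactants: 8 (1.5 equiv); 16 (1.0 equiv)
Product: 17 2-[4,5-bis(methoxymethoxy)-2,3-bis(3-methylbut-2-en-1-yl)phenyl]-3,5-dihydroxy-7-[(3-methylbut-2-en-1-yl)oxy]-4H-chromen-4-one
Conditions: KOt-Bu (2.0 equiv per 8, no free alkoxide), degassed DMSO, 405 nm LEDs, 25 °C, Ar; aq NH4Cl
Reagents that add atoms: none
Why: Proposed new method: the photoexcited 3-oxidochromone anion transfers an electron to the aryl bromide, which loses bromide to give the aryl radical; this adds to the enolate carbon C2 (largest HOMO coefficient, only C–H site of the anion) to give a stabilised semidione radical anion, which is re-oxidised by the chromone-oxyl radical (or couples with it directly) and tautomerises (C2–H to 3-OH) to the flavonol. The closest known reactions are photostimulated SRN1 C-arylation of enolates and of phenoxides/2-naphthoxide and base-promoted homolytic aromatic substitution; radical–anion coupling is near diffusion-controlled, so it should outrun aryl-radical attack on the prenyl groups.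

**Step 12**
Reactants: 17
Product: 18 2-[4,5-bis(methoxymethoxy)-2,3-bis(3-methylbut-2-en-1-yl)phenyl]-3,5,7-trihydroxy-8-(2-methylbut-3-en-2-yl)-4H-chromen-4-one
Conditions: N,N-diethylaniline, 195 °C, Ar, sealed tube
Reagents that add atoms: none
Why: Aromatic Claisen [3,3] rearrangement of the 7-O-prenyl ether delivers the inverted 1,1-dimethylallyl group to C8, the ortho position with the higher C7–C8 bond order in chromones; no stereocentre is formed.

**Step 13**
Reactants: 18
Product: 19 broussoflavonol C
Conditions: 3 M aq HCl/MeOH (1:5), 45 °C
Reagents that add atoms: none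
Why: Mild acetal hydrolysis removes both MOM groups under conditions routinely used on prenylated flavonoids without chroman formation.

## Compound list

1 | resorcinol | Oc1cccc(O)c1 | starting material
2 | 1,3-dimethoxybenzene | COc1cccc(OC)c1 | intermediate
3 | 3,5-dimethoxyphenol | COc1cc(O)cc(OC)c1 | intermediate
4 | methoxyacetic acid | COCC(=O)O | starting material
5 | 3,5,7-trimethoxy-4H-chromen-4-one | COc1cc(OC)c2c(=O)c(OC)coc2c1 | intermediate
6 | 3,5,7-trihydroxy-4H-chromen-4-one | Oc1cc(O)c2c(=O)c(O)coc2c1 | intermediate
7 | prenyl bromide (1-bromo-3-methylbut-2-ene) | CC(C)=CCBr | starting material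
8 | 3,5-dihydroxy-7-[(3-methylbut-2-en-1-yl)oxy]-4H-chromen-4-one | CC(C)=CCOc1cc(O)c2c(=O)c(O)coc2c1 | intermediate
9 | catechol | Oc1ccccc1O | starting material
10 | 1,2-bis(methoxymethoxy)benzene | COCOc1ccccc1OCOC | intermediate
11 | allyl bromide | C=CCBr | starting material
12 | 1-allyl-2,3-bis(methoxymethoxy)benzene | C=CCc1cccc(OCOC)c1OCOC | intermediate
13 | 1-bromo-2-iodo-4,5-bis(methoxymethoxy)-3-(prop-2-en-1-yl)benzene | C=CCc1c(I)c(Br)cc(OCOC)c1OCOC | intermediate
14 | 2-methyl-2-butene | CC=C(C)C | starting material
15 | 1-bromo-2-iodo-4,5-bis(methoxymethoxy)-3-(3-methylbut-2-en-1-yl)benzene | CC(C)=CCc1c(I)c(Br)cc(OCOC)c1OCOC | intermediate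
16 | 1-bromo-4,5-bis(methoxymethoxy)-2,3-bis(3-methylbut-2-en-1-yl)benzene | CC(C)=CCc1c(CC=C(C)C)c(Br)cc(OCOC)c1OCOC | intermediate
17 | 2-[4,5-bis(methoxymethoxy)-2,3-bis(3-methylbut-2-en-1-yl)phenyl]-3,5-dihydroxy-7-[(3-methylbut-2-en-1-yl)oxy]-4H-chromen-4-one | CC(C)=CCOc1cc(O)c2c(=O)c(O)c(-c3cc(OCOC)c(OCOC)c(CC=C(C)C)c3CC=C(C)C)oc2c1 | intermediate
18 | 2-[4,5-bis(methoxymethoxy)-2,3-bis(3-methylbut-2-en-1-yl)phenyl]-3,5,7-trihydroxy-8-(2-methylbut-3-en-2-yl)-4H-chromen-4-one | C=CC(C)(C)c1c(O)cc(O)c2c(=O)c(O)c(-c3cc(OCOC)c(OCOC)c(CC=C(C)C)c3CC=C(C)C)oc12 | intermediate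
19 | broussoflavonol C | C=CC(C)(C)c1c(O)cc(O)c2c(=O)c(O)c(-c3cc(O)c(O)c(CC=C(C)C)c3CC=C(C)C)oc12 | target

## Summary

Total steps: 13.
Longest linear sequence: 8 steps (1–5, then 11–13; the B-ring branch 6–10, then 11–13, is also 8).

Three steps most likely to fail:

- **Step 11 (radical C2-arylation).** Risks are sluggish electron transfer to the electron-rich aryl bromide, hydrodebromination, and competing arylation at C6/C8 of the 5-oxide. Fallback: abandon the radical union for Pd chemistry. MOM-protect 8, lithiate and iodinate C2, and run a Suzuki–Miyaura coupling with the boronic ester made from 16 (t-BuLi, then i-PrOBpin).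
- **Step 8 (sequential iodination/bromination).** Risks are attack at C6 instead of C5 and halogenation of the allyl group. Fallback: build the halide by a different logic. Dibrominate 10 to the 4,5-dibromide, deprotonate at C3 with LDA and prenylate, use sterically selective Pd-catalysed Miyaura borylation at the less hindered C–Br, then Negishi prenylation of the remaining bromide and Cu-mediated iododeboronation.
- **Step 12 (Claisen rearrangement).** Risks are competing migration to C6 with the 5-OH free, and thermal cyclisation of the new 7-OH onto the allyl group. Fallback: drop the sigmatropic step. Install the C8 group by Pd-catalysed branched-selective (γ) Suzuki–Miyaura reverse prenylation of an 8-iodo-5,7-bis(MOM) chromone with prenylboronic acid pinacol ester before the union.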